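0.0917 M h⁻¹ is where I start: that is how fast G leaves the solid up to the teal run's first reading, and the green run, with 1.1 M of Z, reads 0.0845 M h⁻¹ at its own. So I take this pace as the solid's own. What has left the solid without becoming J is dissolved G, which I call D, and it waits for Z.

| flask | G | Z | remark | time |
|---|---|---|---|---|
| teal | 0.44 M | 0.071 M | run made earlier |  |
| green | 0.44 M | 1.1 M | run made earlier |  |
| red | 0.56 M | 0.484 M | run made earlier |  |
| Friday's | 0.12 M | 0.150 M |  | 6.0 h |
| Tuesday's | 0.44 M | 0.484 M |  | 6.0 h |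
| Thursday's | 0.20 M | 0.484 M |  | 6.0 h |
| Wednesday's | 2.0 M | 1.50 M |  | 6.0 h |
| Monday's | 0.80 M | 0.120 M |  | 6.0 h |
| Sunday's | 0.15 M | 1.00 M |  | 6.0 h |

| run | time / h | J / % | G / % |
|---|---|---|---|
| teal | 0.667 | 0 | 86.1 |
| teal | 1.33 | 0.9 | 74.7 |
| teal | 2.00 | 1.7 | 65.5 |
| teal | 2.50 | 2.0 | 59.4 |
| teal | 3.00 | 2.3 | 54.8 |
| green | 0.250 | 0.8 | 95.2 |
| green | 0.417 | 1.4 | 90.9 |
| green | 0.833 | 5.1 | 82.6 |
| green | 1.50 | 12.2 | 70.7 |
| green | 3.00 | 29.6 | 46.4 |
| red | 0.250 | 0.1 | 95.0 |
| red | 0.417 | 0.8 | 93.0 |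
| red | 0.833 | 1.5 | 86.7 |
| red | 1.50 | 4.8 | 78.3 |
| red | 3.00 | 11.8 | 60.8 |

(scatter of a reading: 0.3 percentage points)

- at the start none of G is in solution
- what has only dissolved of G counts as not reacted
- a reading or a percentage of J counts all its forms, free or not

- the flasks put in order of amount of J, in percent of the G charged, best first, at 6.0 h (Friday's / Tuesday's / Thursday's / Wednesday's / Monday's / Sunday's)
- the amount of J, in percent of the G charged of the flask you put first, at 6.0 h
- the amount of J, in percent of the G charged of the flask you put last, at 6.0 h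

Between the green run's last two readings, J grows and D averages:

dJ/dt = 0.0510 M h⁻¹, D = 0.0904 M

Dividing by D and by Z at its charge gives the coefficient k of D + Z → J, as a reading:

k = 1.43 × 10⁻⁴ M⁻¹ s⁻¹

I reckon Sunday's, whose Z per G is 6.67, the highest of the flasks. Holding Z at its charge makes the step pseudo-first-order, so the share of D surviving to time t is e^(−kZt):

kZt = 3.08, so J = 95.4%

One link I can mend by hand is the clock, since D isn't there at the start. Sunday's charge needs τ = 1.64 h to dissolve at that pace, which is shorter than the run, so D starts on average 0.5τ late. The drain number N, the lifetimes of D that the run holds with Z still at its charge and the step still one-way, is then k·Z·(t − 0.5τ):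

N = 2.66, so J = 93.0%

The forecast gives Sunday's > Thursday's > Tuesday's > Friday's > Wednesday's > Monday's, with 72% first and 6% last, and remarks: “Friday versus Wednesday is close”. Its top is lower than my 93.0%.

The flask gives Sunday's > Thursday's > Tuesday's > Friday's > Wednesday's > Monday's, with 68.7% first and 3.47% last.

    G ⇌ D, rate k1*(cs1 - [D]) while solid is left; crystals form when [D] > cs1 (solubility = 0.340 M, k = 8.09 × 10⁻⁵ s⁻¹)
    D + Z ⇌ J (K = 2.22 M⁻¹, k = 2.69 × 10⁻⁴ M⁻¹ s⁻¹)
    E ⇌ J, rate k3*(cs3 - [J]) while solid is left; crystals form when [J] > cs3 (solubility = 0.210 M, k = 5.31 × 10⁻⁴ s⁻¹)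
    Z + J ⇌ Q, settled at all times (K = 1.90 M⁻¹)
    Z ⇌ L (K = 1.50, k = 3.36 × 10⁻⁵ s⁻¹)

Sunday's J stops short of my reckoning mainly because of the backward run from J to D + Z. The same flask without that backward run reaches 94.2%, where N = 2.66 gave 93.0%, and with it Sunday's holds 68.7%. On Thursday's, N is 1.22, which forward gives 70.5%, and the flask holds 40.2%.

All runs stem from a simulated flask from invented constants; noise was put on by code.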